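**Retrosynthetic overview**

1. The aryl ester is attached last to the 4,6-diol; the C6 carbinol comes from chelation-controlled reduction of a bicyclic β-hydroxy ketone (C4–OH, C6=O).
2. The cycloheptene (C1, C5–C10) is closed second, by ring-closing metathesis that forms C8=C9 from an allyl arm on C1 and a 2-methylallyl group on C6.
3. The cyclopentane (C1–C5) is closed first, by forming C4–C5 in an enamine aldol reaction; the angular methyl C15 is carried as a formylmethyl arm (C15–C16HO), held as a lactol by the C4 hydroxyl and cut back by decarbonylation.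
4. Enabling feature: the tertiary carbinol C4 and the oxygenated C6 flank C5 in a 1,3-relationship (aldol retron, C5 α to C6 at the aldehyde level). In addition C15, the C4 hydroxyl and C6 all lie on one face of the five-membered ring, so an achiral keto-trialdehyde with three identical arms on C1 is a sufficient precursor.
5. That precursor, 7-methyl-6-oxo-3,3-bis(2-oxoethyl)octanal, is made from pent-4-enenitrile by two successive allylations, chain extension with 3-methylbutan-2-one and ozonolysis.

Key step: step 7

Remark on numbering: daucane numbering is used for all intermediates (C1 methyl-bearing ring-fusion carbon, C2/C3 cyclopentane CH2, C4 carbinol with isopropyl, C5 ring-fusion CH, C6 ester carbon, C7 CH2, C8 methyl-bearing alkene carbon, C9 alkene CH, C10 CH2, C15 methyl on C1); C16 is the formyl carbon of the arm that is later cut back to C15H3.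

Remark on mixtures: the lactol carbon C16 and, after step 9, the carbinol carbon C6 are carried as epimer mixtures because both centres are cleared in steps 11 and 12; the SMILES leave them open. The new formyl group of the lactol aldehydes may also be masked reversibly as a hemiacetal with the lactol hydroxyl.

**Route**

Step 1
Reactants: 1 pent-4-enenitrile; 2 allyl bromide
Product: 3 2-(prop-2-en-1-yl)pent-4-enenitrile
Conditions: LiN(iPr)2 (1.05 equiv), THF, −78 °C; then 2 (1.0 equiv), −78 °C → 0 °C
Reagents that add atoms: none
Why: α-Alkylation of the fully preformed lithiated nitrile with one equivalent of the allylic bromide (SN2) should stop at the monoallyl stage, no stereocentre arises because C2 then carries two identical allyl groups, and any doubly allylated material is simply the product of step 2.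

Step 2
Reactants: 3 2-(prop-2-en-1-yl)pent-4-enenitrile; 2 allyl bromide
Product: 4 2,2-di(prop-2-en-1-yl)pent-4-enenitrile
Conditions: LiN(iPr)2 (1.1 equiv), THF, −78 °C; then 2 (1.3 equiv), −78 °C → rt
Reagents that add atoms: none
Why: A second α-alkylation of the nitrile-stabilised tertiary carbanion (SN2 on the allylic bromide) builds the quaternary carbon C1 with three identical allyl arms, so no stereocentre arises.

Step 3
Reactants: 4 2,2-di(prop-2-en-1-yl)pent-4-enenitrile
Product: 6 2,2-di(prop-2-en-1-yl)pent-4-enal, via N-aluminated aldimine 5 (not isolated)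
Conditions: iBu2AlH (1.3 equiv), CH2Cl2, −78 °C; then 1 M HCl, 0 °C
Reagents that add atoms: water, O
Why: Nitrile-to-aldehyde reduction stops after one hydride transfer at the N-aluminated aldimine, which is hydrolysed on acidic work-up; the quaternary α-carbon excludes enolisation.

Step 4
Reactants: 6 2,2-di(prop-2-en-1-yl)pent-4-enal; 7 3-methylbutan-2-one
Product: 8 (E)-2-methyl-6,6-di(prop-2-en-1-yl)nona-4,8-dien-3-one
Conditions: 7 (5 equiv), NaOH (aq.), EtOH, 60 °C
Reagents that add atoms: none
Why: Claisen–Schmidt crossed aldol condensation: 6 has no α-hydrogen, and of the two enolates of 7 only the methyl-side adduct can dehydrate, which should give the (E)-enone.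

Step 5
Reactants: 8 (E)-2-methyl-6,6-di(prop-2-en-1-yl)nona-4,8-dien-3-one
Product: 10 2-methyl-6,6-di(prop-2-en-1-yl)non-8-en-3-one, via silyl enol ether 9 (not isolated)
Conditions: [(Ph3P)CuH]6 (5 mol %), PhMe2SiH (1.5 equiv), toluene, rt; then 1 M HCl, THF
Reagents that add atoms: none
Why: Copper hydride conjugate reduction (1,4-hydrosilylation, then hydrolysis of the silyl enol ether) reduces only the polarised enone double bond and leaves the isolated terminal alkenes alone.

Step 6
Reactants: 10 2-methyl-6,6-di(prop-2-en-1-yl)non-8-en-3-one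
Product: 12 7-methyl-6-oxo-3,3-bis(2-oxoethyl)octanal, via tris-ozonide 11 (not isolated)
Conditions: O3, CH2Cl2, −78 °C; then PPh3 (3.3 equiv), −78 °C → rt; used crude
Reagents that add atoms: ozone, [O-][O+]=O
Why: Ozonolysis with reductive work-up cleaves the three terminal alkenes to formyl groups (each loses CH2 as formaldehyde) and does not touch the saturated ketone.

Step 7
Reactants: 12 7-methyl-6-oxo-3,3-bis(2-oxoethyl)octanal
Product: 14 (1R,5R,8R)-3-hydroxy-5-(2-oxoethyl)-1-(propan-2-yl)-2-oxabicyclo[3.2.1]octane-8-carbaldehyde (anomer mixture), via monocyclic aldol trialdehyde 13 (not isolated)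
Conditions: (R)-proline (20 mol %), DMSO (0.02 M), rt
Reagents that add atoms: none
Why: (R)-Proline condenses with one of the three homotopic formylmethyl arms of 12 to an (E)-enamine whose α-carbon (C5) adds to the isopropyl ketone carbon (C4) while the carboxylic acid hydrogen-bonds the ketone oxygen, and hydrolysis of the iminium ion releases the catalyst and aldol 13, whose tertiary hydroxyl then closes a six-membered lactol onto the single formylmethyl arm lying on its own face. The closest known reaction type is the proline-catalysed intramolecular enolexo aldolisation of dicarbonyl compounds (Hajos–Parrish type, ketone acceptor), including its use with dialdehyde and keto-aldehyde substrates. The cyclopentane closes in the 5-(enolexo)-exo-trig mode by forming C4–C5, and the lactol ring closes in the 6-exo-trig mode by O–C bond formation. C4 and C5 are set by the catalyst: the acid-directed transition state should put the new hydroxyl cis to the formyl group, and the (R)-catalyst should expose the enamine face that gives (R)-C5, opposite to the (S)-induction known for (S)-proline with aldehyde donors; C1 needs no selectivity, because whichever arm is cis to the C4 hydroxyl becomes the lactol (the later C15 methyl) and the trans arm becomes C10–C9. The step needs aldehyde-donor/ketone-acceptor chemoselectivity, which the substrate secures because the secondary amine forms enamines with the unhindered aldehydes far faster than with the α-branched ketone, an aldol closure between two arms would need a four-membered ring, and high dilution disfavours intermolecular aldol reaction. Lactol formation also removes the tertiary hydroxyl and, through reversible hemiacetal formation, the new formyl group from the equilibrium, which opposes retro-aldol cleavage and dehydration.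

Step 8
Reactants: 14 lactol dialdehyde
Product: 15 (1R,5R,8R)-3-hydroxy-1-(propan-2-yl)-5-(prop-2-en-1-yl)-2-oxabicyclo[3.2.1]octane-8-carbaldehyde (anomer mixture)
Conditions: Ph3P=CH2 (2.1 equiv; from Ph3PCH3Br and KN(SiMe3)2), THF, −78 °C; AcOH quench at −78 °C
Reagents that add atoms: methylenetriphenylphosphorane, C=P(c1ccccc1)(c1ccccc1)c1ccccc1
Why: Wittig methylenation should convert only the unhindered formyl group of the trans CH2CHO arm, because the first equivalent of ylide merely deprotonates the lactol hydroxyl, the lactolate stays closed at −78 °C, and the C6 formyl group is flanked by two quaternary carbons and reversibly masked as a hemiacetal.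

Step 9
Reactants: 15 lactol aldehyde with allyl arm
Product: 16 1-[(1R,5R,8S)-3-hydroxy-1-(propan-2-yl)-5-(prop-2-en-1-yl)-2-oxabicyclo[3.2.1]octan-8-yl]-3-methylbut-3-en-1-ol (mixture at C6 and C16)
Conditions: CH2=C(CH3)CH2MgCl (3 equiv), THF, −78 °C; aq. NH4Cl
Reagents that add atoms: 2-methylallylmagnesium chloride, CC(=C)C[Mg]Cl
Why: Grignard 1,2-addition to the remaining aldehyde installs C7, C8 and C14, the magnesium lactolate should not open at −78 °C, and the configuration of the new carbinol C6 does not matter because it is erased in step 12.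

Step 10
Reactants: 16 diene lactol
Product: 17 tricyclic lactol: the hexahydroazulene-3,4-diol skeleton of 18 in which C15 is a CH2 joined through a CH(OH) carbon (C16) to the C4 oxygen (six-membered lactol bridging C1 and C4; mixture at C6 and C16)
Conditions: second-generation Grubbs catalyst RuCl2(=CHPh)(PCy3)(H2IMes) (5 mol %), CH2Cl2 (0.005 M), 40 °C
Reagents that add atoms: none
Why: Ring-closing olefin metathesis between the monosubstituted and the 1,1-disubstituted alkene releases ethene and closes the seven-membered ring with the trisubstituted C8=C9 bond exactly in place; the two arms are trans on the cyclopentane, which gives the trans ring fusion without creating a stereocentre.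

Step 11
Reactants: 17 tricyclic lactol
Product: 18 (3R,3aS,8aR)-6,8a-dimethyl-3-(propan-2-yl)-1,2,3,3a,4,5,8,8a-octahydroazulene-3,4-diol (mixture at C4 of the azulene, that is C6)
Conditions: [Rh(Ph2P(CH2)3PPh2)2]Cl (5 mol %), diglyme, 160 °C, N2 stream
Reagents that add atoms: none
Why: Tsuji–Wilkinson decarbonylation acts on the open hydroxy-aldehyde form of the lactol (oxidative addition of the formyl C–H bond, CO extrusion, reductive elimination), as is known for unprotected aldoses, and turns the C15H2–C16HO arm into the C15 methyl group and frees the C4 hydroxyl without touching a stereocentre.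

Step 12
Reactants: 18 diol (C6 epimers)
Product: 19 (3R,3aR,8aR)-3-hydroxy-6,8a-dimethyl-3-(propan-2-yl)-2,3,3a,5,8,8a-hexahydroazulen-4(1H)-one
Conditions: Dess–Martin periodinane (1.5 equiv), NaHCO3, CH2Cl2, 0 °C → rt
Reagents that add atoms: none
Why: Dess–Martin oxidation converts both epimers of the secondary C6 carbinol into one ketone under buffered, non-basic conditions that spare the tertiary alcohol and should avoid retro-aldol cleavage and conjugation of the β,γ-double bond.

Step 13
Reactants: 19 β-hydroxy ketone
Product: 20 (3R,3aS,4R,8aR)-6,8a-dimethyl-3-(propan-2-yl)-1,2,3,3a,4,5,8,8a-octahydroazulene-3,4-diol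
Conditions: Zn(BH4)2 (2 equiv), Et2O, −20 °C; aq. NH4Cl
Reagents that add atoms: none
Why: Chelation-controlled hydride reduction of the β-hydroxy ketone: zinc bridges the C4 hydroxyl and the C6 carbonyl oxygen, and hydride should add to C6 from the face of the small C5 hydrogen, anti to the quaternary C1 with its angular methyl, which sets (R)-C6 with the hydroxyl syn to the C4 hydroxyl.

Step 14
Reactants: 20 diol; 21 4-acetoxybenzoyl chloride
Product: 22 (3R,3aS,4R,8aR)-3-hydroxy-6,8a-dimethyl-3-(propan-2-yl)-1,2,3,3a,4,5,8,8a-octahydroazulen-4-yl 4-acetoxybenzoate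
Conditions: 21 (1.5 equiv), Et3N, DMAP (cat.), CH2Cl2, 0 °C → rt
Reagents that add atoms: none
Why: DMAP-catalysed acylation with the acid chloride should esterify only the secondary C6 hydroxyl, the tertiary C4 hydroxyl being too hindered to react.

Step 15
Reactants: 22 acetate-protected ester
Product: 23 (3R,3aS,4R,8aR)-3-hydroxy-6,8a-dimethyl-3-(propan-2-yl)-1,2,3,3a,4,5,8,8a-octahydroazulen-4-yl 4-hydroxybenzoate (target)
Conditions: pyrrolidine (3 equiv), CH2Cl2, 0 °C
Reagents that add atoms: none
Why: Aminolysis cleaves the activated phenolic acetate much faster than the hindered benzoate of the secondary alcohol, which unveils the phenol.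

**Compound list**

1 | pent-4-enenitrile | C=CCCC#N | starting material
2 | allyl bromide (3-bromoprop-1-ene) | C=CCBr | starting material
3 | 2-(prop-2-en-1-yl)pent-4-enenitrile | C=CCC(CC=C)C#N | intermediate
4 | 2,2-di(prop-2-en-1-yl)pent-4-enenitrile | C=CCC(CC=C)(CC=C)C#N | intermediate
5 | N-(diisobutylalumanyl)-2,2-di(prop-2-en-1-yl)pent-4-en-1-imine | C=CCC(CC=C)(CC=C)C=N[Al](CC(C)C)CC(C)C | intermediate
6 | 2,2-di(prop-2-en-1-yl)pent-4-enal | C=CCC(CC=C)(CC=C)C=O | intermediate
7 | 3-methylbutan-2-one | CC(C)C(C)=O | starting material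
8 | (E)-2-methyl-6,6-di(prop-2-en-1-yl)nona-4,8-dien-3-one | CC(C)C(=O)/C=C/C(CC=C)(CC=C)CC=C | intermediate
9 | dimethyl(phenyl)silyl enol ether of 10, {[2-methyl-6,6-di(prop-2-en-1-yl)nona-3,8-dien-3-yl]oxy}dimethyl(phenyl)silane | CC(C)C(O[Si](C)(C)c1ccccc1)=CCC(CC=C)(CC=C)CC=C | intermediate
10 | 2-methyl-6,6-di(prop-2-en-1-yl)non-8-en-3-one | CC(C)C(=O)CCC(CC=C)(CC=C)CC=C | intermediate
11 | 2-methyl-7-(1,2,4-trioxolan-3-yl)-6,6-bis(1,2,4-trioxolan-3-ylmethyl)heptan-3-one | CC(C)C(=O)CCC(CC1OCOO1)(CC1OCOO1)CC1OCOO1 | intermediate
12 | 7-methyl-6-oxo-3,3-bis(2-oxoethyl)octanal | CC(C)C(=O)CCC(CC=O)(CC=O)CC=O | intermediate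
13 | (1R,2R)-2-hydroxy-5,5-bis(2-oxoethyl)-2-(propan-2-yl)cyclopentane-1-carbaldehyde (OH and CHO cis) | O=CCC1(CC=O)CC[C@@](O)(C(C)C)[C@@H]1C=O | intermediate
14 | (1R,5R,8R)-3-hydroxy-5-(2-oxoethyl)-1-(propan-2-yl)-2-oxabicyclo[3.2.1]octane-8-carbaldehyde | O=CC[C@@]1(CC2O)CC[C@@](O2)(C(C)C)[C@@H]1C=O | intermediate
15 | (1R,5R,8R)-3-hydroxy-1-(propan-2-yl)-5-(prop-2-en-1-yl)-2-oxabicyclo[3.2.1]octane-8-carbaldehyde | C=CC[C@@]1(CC2O)CC[C@@](O2)(C(C)C)[C@@H]1C=O | intermediate
16 | 1-[(1R,5R,8S)-3-hydroxy-1-(propan-2-yl)-5-(prop-2-en-1-yl)-2-oxabicyclo[3.2.1]octan-8-yl]-3-methylbut-3-en-1-ol | C=CC[C@@]1(CC2O)CC[C@@](O2)(C(C)C)[C@@H]1C(O)CC(C)=C | intermediate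
17 | tricyclic lactol (trans-fused hydroazulene; C15H2–C16H(OH)–O bridge from C1 to C4; C6 carbinol) | CC1=CC[C@@]2(CC3O)CC[C@@](O3)(C(C)C)[C@@H]2C(O)C1 | intermediate
18 | (3R,3aS,8aR)-6,8a-dimethyl-3-(propan-2-yl)-1,2,3,3a,4,5,8,8a-octahydroazulene-3,4-diol (C6 epimers) | CC1=CC[C@@]2(C)CC[C@@](O)(C(C)C)[C@@H]2C(O)C1 | intermediate
19 | (3R,3aR,8aR)-3-hydroxy-6,8a-dimethyl-3-(propan-2-yl)-2,3,3a,5,8,8a-hexahydroazulen-4(1H)-one | CC1=CC[C@@]2(C)CC[C@@](O)(C(C)C)[C@@H]2C(=O)C1 | intermediate
20 | (3R,3aS,4R,8aR)-6,8a-dimethyl-3-(propan-2-yl)-1,2,3,3a,4,5,8,8a-octahydroazulene-3,4-diol | CC1=CC[C@@]2(C)CC[C@@](O)(C(C)C)[C@@H]2[C@H](O)C1 | intermediate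
21 | 4-acetoxybenzoyl chloride | CC(=O)Oc1ccc(cc1)C(Cl)=O | starting material
22 | (3R,3aS,4R,8aR)-3-hydroxy-6,8a-dimethyl-3-(propan-2-yl)-1,2,3,3a,4,5,8,8a-octahydroazulen-4-yl 4-acetoxybenzoate | CC1=CC[C@@]2(C)CC[C@@](O)(C(C)C)[C@@H]2[C@H](OC(=O)c2ccc(OC(C)=O)cc2)C1 | intermediate
23 | (3R,3aS,4R,8aR)-3-hydroxy-6,8a-dimethyl-3-(propan-2-yl)-1,2,3,3a,4,5,8,8a-octahydroazulen-4-yl 4-hydroxybenzoate | CC1=CC[C@@]2(C)CC[C@@](O)(C(C)C)[C@@H]2[C@H](OC(=O)c2ccc(O)cc2)C1 | target

**Step count and risks**

Total step count: 15. Longest linear sequence: 15 steps (1 to 23).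

Steps most likely to fail:

Step 7. What may go wrong: too little face discrimination in the enamine addition to the hindered ketone (erosion of enantiomeric purity), or intermolecular aldol oligomerisation overtaking ring closure. Fallback: setting out from 12, the same cyclisation is run under achiral enamine catalysis (pyrrolidine and acetic acid, high dilution). The lactol lock still fixes the relative configuration, so this should give the racemate, that is 14 together with its mirror image ent-14 F1. The enantiomers are then separated by preparative chromatography on a chiral stationary phase, and 14 rejoins the route at step 8.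

Step 8. What may go wrong: loss of chemoselectivity through base-triggered opening of the lactol and hemiacetal network, so that the C6 formyl group or the unmasked lactol aldehyde is methylenated as well, or the β-oxygenated aldehyde undergoes elimination. Fallback: setting out from 14, the free formyl group is homologated to the terminal alkyne with dimethyl (1-diazo-2-oxopropyl)phosphonate, K2CO3 and MeOH at 0 °C (Seyferth–Gilbert homologation, far less basic than a phosphorus ylide). This should give (1R,5R,8R)-3-hydroxy-1-(propan-2-yl)-5-(prop-2-yn-1-yl)-2-oxabicyclo[3.2.1]octane-8-carbaldehyde F2. Semihydrogenation of F2 over Pd/CaCO3 poisoned with Pb(OAc)2 and quinoline returns 15.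

Step 11. What may go wrong: migration of the C8=C9 double bond by rhodium hydride species at 160 °C, or stalling because the lactol drains into an unreactive acetal with the C6 hydroxyl. Fallback: setting out from 17, TEMPO (cat.) and PhI(OAc)2 should oxidise the lactol, but not the hindered secondary alcohol, to the corresponding bridged δ-lactone F3. CsOH in aqueous THF opens it to cesium [(3R,3aS,8aR)-3,4-dihydroxy-6-methyl-3-(propan-2-yl)-1,2,3,3a,4,5,8,8a-octahydroazulen-8a-yl]acetate F4. Visible-light photoredox hydrodecarboxylation of this carboxylate ([Ir(dF(CF3)ppy)2(dtbbpy)]PF6 as photocatalyst, a thiol as hydrogen-atom donor) then delivers 18.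

**Further compounds**

F1 | step 7 | (1S,5S,8S)-3-hydroxy-5-(2-oxoethyl)-1-(propan-2-yl)-2-oxabicyclo[3.2.1]octane-8-carbaldehyde (ent-14) | O=CC[C@]1(CC2O)CC[C@](O2)(C(C)C)[C@H]1C=O
F2 | step 8 | (1R,5R,8R)-3-hydroxy-1-(propan-2-yl)-5-(prop-2-yn-1-yl)-2-oxabicyclo[3.2.1]octane-8-carbaldehyde | C#CC[C@@]1(CC2O)CC[C@@](O2)(C(C)C)[C@@H]1C=O
F3 | step 11 | bridged δ-lactone of 17 (C16 as lactone carbonyl on the C4 oxygen; C6 carbinol) | CC1=CC[C@@]2(CC3=O)CC[C@@](O3)(C(C)C)[C@@H]2C(O)C1
F4 | step 11 | cesium [(3R,3aS,8aR)-3,4-dihydroxy-6-methyl-3-(propan-2-yl)-1,2,3,3a,4,5,8,8a-octahydroazulen-8a-yl]acetate | CC1=CC[C@@]2(CC(=O)[O-])CC[C@@](O)(C(C)C)[C@@H]2C(O)C1.[Cs+]
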